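## Analysis of the target

Target 38 is a cyclohexene (ring D), numbered here C1 (alkene carbon carrying the 4-methylpent-3-enyl chain), C2 (alkene CH) and C3 to C6. C3 carries C6 of a (2S)-5,7-dihydroxyflavanone (benzo ring A, pyranone ring C, 2,4-dihydroxyphenyl ring B). C4 carries a 2,4-dihydroxy-3-prenylbenzoyl group (ring F) and C5 a 2,4-dihydroxyphenyl group (ring E). The ring stereocentres C3 (R), C4 (R) and C5 (S) are all-trans: the aryl groups on C3 and C5 are cis to each other and the aroyl group on C4 is trans to both. This is the all-equatorial, thermodynamically preferred arrangement, so the enolisable centre C4 is self-correcting. The fourth stereocentre, C2 of the chromanone, is too remote to be controlled by ring D. Sensitive features are eight phenols, two trisubstituted alkenes (the prenyl group sits between two phenols and closes to a chroman under acid) and the flavanone, which opens to a chalcone under base with loss of the C2 configuration. The difficulties are the fixed position of the ring alkene next to three contiguous, heavily arylated stereocentres, and the need to tell the three oxygens of ring A apart: ring D sits between two hydroxyls and the pyranone oxygen is para to it. The strategy rests on one observation. C1=C2 with its chain is terminal alkyne 10 in disguise, and C3, C4, C5 (aryl) and C6 are the four carbons of 3-arylcyclobutanone 7, with C3 as the carbonyl carbon. Joining C2 to C3 and C1 to C6 gives enone 11, whose carbonyl (C3) and α-methylene (C4) lie exactly where ring A and the aroyl group must go.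

## Retrosynthetic reasoning

38 from 37. The last operation only removes eight methoxymethyl ethers. One acid-labile group on every phenol keeps the end of the route to a single step and leaves no base-mediated operation after the flavanone exists.

37 from 32 and 36. The bond between chromanone C2 and ring B is cut. Because C2 cannot be controlled by ring D, it is set by a chiral catalyst in a conjugate arylation of chromone 32 with boronic acid 36. Cutting here, and not at O1–C2 (a chalcone closure), avoids a reversible ring closure with no inherent facial preference.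

32 from 30, and 30 back to 25. The pyranone is cut at O1–C2 and C2–C3, a one-carbon insertion between the acetyl methyl group and an ortho oxygen of an acetophenone. Which ortho oxygen closes the ring decides between the 6- and the 8-linked chromanone. The oxygen next to ring D must therefore be blocked and the other one free. This is arranged from triol 25 by a short staging (26, 27, 28, 29) that uses the steric difference between the two ortho hydroxyls. The ring F ketone of 30 comes from the carbinol of 29.

25 from 23 and 24. The C3–ring A bond is cut because C3, the former carbonyl carbon, can be ionised as an allylic cation. The nucleophile 24 already carries the acetyl group and has two equivalent free ring carbons, so only one regioisomer can form. The forward reaction must deliver ring A to C3 (not C1) and trans to the C4 substituent.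

23 from 11 and 19, through 21 and 22. The bond between C4 and the ring F carbonyl carbon is cut as an aldol of the kinetic enolate of 11 with aldehyde 19. An aldol is preferred to an acylation, which would give a β-diketone whose ring carbonyl could no longer be reduced selectively. The carbinol is silylated (22) and the ring ketone reduced (23) to provide the leaving group at C3.

11 from 7 and 10. C2–C3 and C1–C6 are cut. The forward reaction inserts the two alkyne carbons of 10 into one acyl–carbon bond of 7 on zerovalent nickel. It closes ring D, places the alkene and the chain, and sets C5 by choosing one of two enantiotopic ring bonds. No other disconnection in the route creates so much of the target in one step, and both partners are simple.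

7 from 3 and 4; 10 from 8 and 9. The cyclobutanone is cut to styrene 3 and dichloroketene 5 (from 4), with the chlorines removed from 6. Styrene 3 comes from aldehyde 2, and 2 from 1. Alkyne 10 is the alkylation product of 9 with 8. All of this is routine, so the risk sits in the key step.

19 and 36 from 13. Both side fragments come from ether 13 (from 12). Metalation between the two oxygens and coupling with 14 gives 16, and a second metalation and formylation gives 19. Bromination of 13 to 33 and borylation gives 36.

## Alternatives that were turned down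

Alternative 1: The C3–C4 bond and the C1=C2 alkene are traced back to a [3,3] shift. Ring D is opened between C1 and an oxygen, which leads to styryl δ-lactone A1; its ring oxygen sits on the tertiary allylic carbon C1 and its α-carbon is the future C4. In the forward direction the silyl ketene acetal of A1 would contract through a boat-shaped transition state to the all-cis cyclohexenecarboxylic acid A2. In its favour, this is established sigmatropic chemistry, it forms C3–C4 and two stereocentres at once by chirality transfer, and ring A arrives with its para oxygen already distinguished from the two ortho oxygens. On that last point it is stronger than the chosen route, which spends four protecting-group steps on the same distinction. Against it, A1 needs a stereodefined, fully substituted carbinol carbon that is tertiary, allylic and conjugated to an electron-rich styrene, and therefore ionises easily. The rearrangement also puts C4 cis to both neighbours, so C4 must be inverted later. Finally, the carboxyl group of A2 lies between two aryl-bearing carbons and still has to become the ring F ketone by aryl-metal addition at a very hindered centre. The risk is moved from the key step into the precursor and the route becomes longer. The chosen strategy instead makes ring D from 7 and 10 in one catalytic step and introduces the C4 and C3 substituents directly trans.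

Alternative 2: Here ring A is built, not attached. Three of its bonds are cut back to siloxyalkyne A3 on C3 and 3-(allyloxy)cyclobut-2-en-1-one A4. On heating, A4 would open to a vinylketene that adds to the alkyne; four-electron ring opening and six-electron ring closure then give phenol A5, whose three oxygens carry three different groups. This solves the oxygen differentiation of ring A by construction and keeps acid away from the sensitive groups, and on both counts it is stronger than the Friedel–Crafts step of the chosen route. Against it, the tactic belongs to the end of a synthesis. It presupposes ring D with all three stereocentres and an ynol ether on C3, so the central problem is left open. The siloxyalkyne needs several steps from a C3 carboxyl or alkyne, the vinylketene can be intercepted by the two electron-rich trisubstituted alkenes, and A5 has only a protected hydroxymethyl group on C4, so ring F still needs oxidation, aryl addition and a second oxidation. The chosen route spends its effort on ring D itself and brings in ring A as 24 in one bond-forming step, at the price of the protecting-group staging.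

Alternative 3: Ring F is built last. Its bonds C1'–C2' and C5'–C6' are cut back to terminal ynone A6 on C4 and the prenyl-bearing bis(silyloxy)diene A7. Cycloaddition, loss of the methoxy group as its alcohol and loss of the silyl groups would give A8, in which only the ring F hydroxyls are free. The regiochemistry of the acyl resorcinol is fixed by the polarity match of diene and ynone. The prenyl group with its two flanking phenols appears only at the end, and no ionisable benzylic carbinol next to ring D ever exists. On this last point it is stronger than the chosen route, whose step 13 must tolerate such a centre. Against it, the tactic again presupposes everything else: ring D, its stereocentres and the complete flavanone. The ynone is a strong acceptor next to an enolisable centre and has to be made from a carboxyl-level group on C4 in several steps, and A7 is fully substituted at its reacting terminus, so the cycloaddition should be slow. The chosen route introduces ring F with its prenyl group in one aldol with aldehyde 19 and solves the ring and C5 first.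

Key step: step 6

Remarks on the chemistry:
- The sense of induction of the chiral ligands in steps 6 and 22 cannot be read from their structures; in each case the ligand antipode that gives the stated configuration is used.
- 24 is used anhydrous.
- ArE = 2,4-bis(methoxymethoxy)phenyl; ArF = 2,4-bis(methoxymethoxy)-3-(3-methylbut-2-en-1-yl)phenyl; MOM = methoxymethyl; TBS = tert-butyldimethylsilyl.
- The ring A oxygens are called O2, O4 and O6 after the acetophenone numbering of 25 (acetyl on C1, ring D on C3). O6 becomes the pyranone oxygen; O2 and O4 become the 5- and 7-hydroxyls.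

## Route

Step 1
Reactants: 1 2,4-dihydroxybenzaldehyde
Product: 2 2,4-bis(methoxymethoxy)benzaldehyde
Conditions: NaH (2.4 equiv), MOMCl (2.5 equiv), THF/DMF, 0 °C → rt
Reagents that add atoms: chloromethyl methyl ether, COCCl
Why: O-alkylation of both phenoxides (acetal protection); NaH is used because the ortho hydroxyl is hydrogen-bonded to the aldehyde and resists amine bases.

Step 2
Reactants: 2 2,4-bis(methoxymethoxy)benzaldehyde
Product: 3 1-ethenyl-2,4-bis(methoxymethoxy)benzene
Conditions: Ph3PCH3Br, KOt-Bu, THF, 0 °C → rt
Reagents that add atoms: methyltriphenylphosphonium bromide, C[P+](c1ccccc1)(c1ccccc1)c1ccccc1.[Br-]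
Why: Wittig methylenation of a non-enolisable aryl aldehyde; the acetals are inert to the ylide.

Step 3
Reactants: 3 1-ethenyl-2,4-bis(methoxymethoxy)benzene; 4 trichloroacetyl chloride
Product: 6 3-[2,4-bis(methoxymethoxy)phenyl]-2,2-dichlorocyclobutan-1-one (racemic), via dichloroketene 5 (not isolated)
Conditions: Zn(Cu), Et2O/DME, ultrasound, 20 °C, slow addition of 4
Reagents that add atoms: none
Why: [2+2] cycloaddition of dichloroketene (made by zinc dechlorination of 4) with the electron-rich styrene; the nucleophilic CH2 terminus bonds to the ketene carbonyl carbon, so the aryl group ends on C3 next to CCl2. DME ties up ZnCl2 and protects the acetals; the racemic stereocentre disappears in step 4.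

Step 4
Reactants: 6 3-[2,4-bis(methoxymethoxy)phenyl]-2,2-dichlorocyclobutan-1-one
Product: 7 3-[2,4-bis(methoxymethoxy)phenyl]cyclobutan-1-one
Conditions: Zn, AcOH, rt
Reagents that add atoms: none
Why: Reductive dechlorination of the α,α-dichloroketone through zinc enolates that AcOH protonates; 7 is achiral, with a mirror plane through C1 and C3.

Step 5
Reactants: 8 5-bromo-2-methylpent-2-ene; 9 lithium acetylide (used as its ethylenediamine complex)
Product: 10 6-methylhept-5-en-1-yne
Conditions: DMSO, 10 °C → rt
Reagents that add atoms: none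
Why: SN2 alkylation of the acetylide by a primary homoallylic bromide in a dipolar aprotic solvent; the trisubstituted alkene is untouched.

Step 6
Reactants: 7 3-[2,4-bis(methoxymethoxy)phenyl]cyclobutan-1-one; 10 6-methylhept-5-en-1-yne
Product: 11 (5S)-5-[2,4-bis(methoxymethoxy)phenyl]-3-(4-methylpent-3-en-1-yl)cyclohex-2-en-1-one
Conditions: Ni(cod)2 (10 mol%), BINOL N,N-bis(1-phenylethyl)phosphoramidite (20 mol%; diastereomer with all three descriptors alike, using the enantiomer that gives 11), toluene, 80 °C; 10 (2 equiv) added over 8 h
Reagents that add atoms: none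
Why: Proposed new method: zerovalent nickel is expected to couple the carbonyl group of 7 and the triple bond of 10 oxidatively to a spiro-oxanickelacyclopentene of divalent nickel, in which the hydrogen-bearing alkyne carbon is bonded to the crowded carbonyl carbon (the C2–C3 bond) and the chain-bearing carbon to nickel; strain-driven β-carbon elimination of one ring CH2–C(O) bond then opens the four-membered ring to a seven-membered nickelacycle, and C(sp2)–C(sp3) reductive elimination forms C1–C6 and returns zerovalent nickel. The closest known reaction type is the Ni(cod)2/phosphine-catalysed intermolecular (4+2) coupling of cyclobutanones with internal alkynes, together with enantioselective nickel-catalysed carbon–carbon cleavage of prochiral cyclobutanones in intramolecular alkene insertions with phosphoramidite ligands; a terminal alkyne and an intermolecular choice between enantiotopic bonds have not been shown. Ring D is closed by reductive elimination from the seven-membered metallacycle, that is, by net insertion of the two alkyne carbons into an acyl–carbon bond. The only new stereocentre, C5, arises because the two CH2–C(O) bonds of 7 are enantiotopic; the chiral phosphoramidite shields one face of the planar oxanickelacycle, so only one of the two methylene groups can migrate to nickel (ligand control). The step needs regioselectivity (hydrogen terminus to the carbonyl carbon), which the size difference between hydrogen and the chain at the fully substituted spiro carbon should secure; it needs chemoselectivity against alkyne oligomerisation, met by slow addition of 10; and reductive elimination must outrun β-hydride elimination at the aryl-bearing carbon, which a bulky π-acidic phosphoramidite favours. The trisubstituted alkene of 10 and the aryl acetals of 7 are poor ligands for nickel and should not interfere.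

Step 7
Reactants: 12 benzene-1,3-diol (resorcinol)
Product: 13 1,3-bis(methoxymethoxy)benzene
Conditions: NaH, MOMCl, THF/DMF, 0 °C → rt
Reagents that add atoms: chloromethyl methyl ether, COCCl
Why: Double O-alkylation of the bis-phenoxide.

Step 8
Reactants: 13 1,3-bis(methoxymethoxy)benzene; 14 1-bromo-3-methylbut-2-ene (prenyl bromide)
Product: 16 1,3-bis(methoxymethoxy)-2-(3-methylbut-2-en-1-yl)benzene, via 2,6-bis(methoxymethoxy)phenyllithium 15 (not isolated)
Conditions: n-BuLi, THF, 0 °C → rt; then CuBr·SMe2 (10 mol%), 14, −78 °C → rt
Reagents that add atoms: none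
Why: Directed ortho-metalation; the two acetal oxygens cooperate to place lithium on the carbon between them. Copper-catalysed coupling with the primary allylic bromide gives the unrearranged prenyl arene.

Step 9
Reactants: 16 1,3-bis(methoxymethoxy)-2-(3-methylbut-2-en-1-yl)benzene
Product: 19 2,4-bis(methoxymethoxy)-3-(3-methylbut-2-en-1-yl)benzaldehyde, via 2,4-bis(methoxymethoxy)-3-(3-methylbut-2-en-1-yl)phenyllithium 17 (not isolated), via lithium α-(dimethylamino)benzyl alkoxide 18 (not isolated)
Conditions: n-BuLi, TMEDA, THF, 0 °C; DMF, −78 °C → rt; H2O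
Reagents that add atoms: N,N-dimethylformamide, CN(C)C=O
Why: Second directed ortho-metalation at the only kind of position still ortho to an acetal oxygen (C4 and C6 are equivalent), then formylation; the amino alkoxide 18 collapses to the aldehyde on aqueous work-up.

Step 10
Reactants: 11 (5S)-5-[2,4-bis(methoxymethoxy)phenyl]-3-(4-methylpent-3-en-1-yl)cyclohex-2-en-1-one; 19 2,4-bis(methoxymethoxy)-3-(3-methylbut-2-en-1-yl)benzaldehyde
Product: 21 (5S,6S)-5-ArE-6-[hydroxy(ArF)methyl]-3-(4-methylpent-3-en-1-yl)cyclohex-2-en-1-one (both carbinol epimers), via lithium cross-conjugated dienolate 20 (not isolated)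
Conditions: LiN(i-Pr)2 (1.1 equiv), THF, −78 °C; 19 (1.2 equiv), −78 °C; AcOH quench at −78 °C
Reagents that add atoms: none
Why: Kinetic deprotonation at the α'-methylene (the future C4) gives dienolate 20; aldol addition to the non-enolisable aldehyde should occur anti to the neighbouring aryl group on C5, which sets C4 trans to C5. The carbinol configuration is uncontrolled and is erased in step 18.

Step 11
Reactants: 21 aldol adduct
Product: 22 tert-butyldimethylsilyl ether of 21 (ring stereocentres unchanged)
Conditions: TBSOTf (1.3 equiv), 2,6-lutidine, CH2Cl2, −78 °C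
Reagents that add atoms: tert-butyldimethylsilyl trifluoromethanesulfonate, CC(C)(C)[Si](C)(C)OS(=O)(=O)C(F)(F)F
Why: Silylation blocks retro-aldol and dehydration and turns the benzylic oxygen into a poor leaving group for step 13; low temperature and a small excess keep the aryl acetals intact.

Step 12
Reactants: 22 silyl ether
Product: 23 5-ArE-6-[(tert-butyldimethylsilyloxy)(ArF)methyl]-3-(4-methylpent-3-en-1-yl)cyclohex-2-en-1-ol (ring stereocentres at C5 and C6 as in 22; both C1 epimers)
Conditions: NaBH4, CeCl3·7H2O, MeOH/THF, −40 → 0 °C
Reagents that add atoms: none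
Why: Luche 1,2-reduction of the enone; both alcohol epimers are used because this carbon (C3 of ring D) becomes planar in step 13.

Step 13
Reactants: 23 allylic alcohol; 24 1-(2,4,6-trihydroxyphenyl)ethan-1-one
Product: 25 1-{3-[(1R,5S,6R)-5-ArE-6-[(tert-butyldimethylsilyloxy)(ArF)methyl]-3-(4-methylpent-3-en-1-yl)cyclohex-2-en-1-yl]-2,4,6-trihydroxyphenyl}ethan-1-one (carbinol epimers)
Conditions: 24 (3 equiv), (±)-camphor-10-sulfonic acid (15 mol%), 4 Å MS, CH2Cl2/MeCN, −10 °C → rt
Reagents that add atoms: none
Why: Friedel–Crafts allylic alkylation: acid ionises the allylic alcohol to a cation spanning C1–C3, and 24, whose two free ring carbons are equivalent, can give only one regioisomer. It attacks the secondary terminus C3 (attack at C1 would build a quaternary carbon) from the face opposite the C4 substituent, which sets C3 trans to C4 and cis to the aryl group on C5, as in the coupling of resorcinols with menthadienol.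

Step 14
Reactants: 25 triol
Product: 26 O4,O6-bis(tert-butyldimethylsilyl) ether of 25 (O2 hydroxyl free)
Conditions: TBSCl (2.3 equiv), imidazole, DMF, 0 °C
Reagents that add atoms: tert-butyldimethylsilyl chloride, CC(C)(C)[Si](C)(C)Cl
Why: Silylation of the two more accessible phenols; the O2 hydroxyl, squeezed between the acetyl group and ring D and hydrogen-bonded to the carbonyl, should remain free.

Step 15
Reactants: 26 bis-silyl ether
Product: 27 O2-methoxymethyl ether of 26
Conditions: NaH, MOMCl, THF, 0 °C → rt
Reagents that add atoms: chloromethyl methyl ether, COCCl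
Why: Alkylation of the hindered, chelated phenoxide needs the sodium salt; the oxygen that must not close the pyranone is now blocked permanently.

Step 16
Reactants: 27 tris-silyl compound
Product: 28 1-{3-[(1R,5S,6R)-5-ArE-6-[hydroxy(ArF)methyl]-3-(4-methylpent-3-en-1-yl)cyclohex-2-en-1-yl]-4,6-dihydroxy-2-(methoxymethoxy)phenyl}ethan-1-one (carbinol epimers)
Conditions: Bu4NF (5 equiv), AcOH (5 equiv), THF, 0 → 45 °C
Reagents that add atoms: none
Why: Fluoride cleaves the two aryl silyl ethers and the benzylic silyl ether in one operation; buffering with AcOH keeps the medium near neutral.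

Step 17
Reactants: 28 diphenol carbinol
Product: 29 O4-methoxymethyl ether of 28 (O6 hydroxyl and carbinol free)
Conditions: MOMCl (1.1 equiv), i-Pr2NEt, CH2Cl2, 0 °C
Reagents that add atoms: chloromethyl methyl ether, COCCl
Why: With an amine base only the non-chelated phenol para to the acetyl group reacts; the O6 hydroxyl, now the sole hydrogen-bond donor to the carbonyl, and the secondary alcohol are left.

Step 18
Reactants: 29 carbinol
Product: 30 1-{3-[(1R,5S,6R)-5-ArE-6-(ArF-carbonyl)-3-(4-methylpent-3-en-1-yl)cyclohex-2-en-1-yl]-6-hydroxy-2,4-bis(methoxymethoxy)phenyl}ethan-1-one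
Conditions: Dess–Martin periodinane, CH2Cl2, 0 °C → rt
Reagents that add atoms: none
Why: Oxidation of the secondary benzylic alcohol to the ring F ketone merges the carbinol epimers; the chelated, acyl-deactivated phenol should be inert. C4 is already in the stable trans,trans arrangement.

Step 19
Reactants: 30 hydroxyacetophenone
Product: 32 6-[(1R,5S,6R)-5-ArE-6-(ArF-carbonyl)-3-(4-methylpent-3-en-1-yl)cyclohex-2-en-1-yl]-5,7-bis(methoxymethoxy)-4H-chromen-4-one, via enaminone 31 (not isolated)
Conditions: Me2NCH(OMe)2, toluene, 90 °C; then AcOH, 60 °C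
Reagents that add atoms: N,N-dimethylformamide dimethyl acetal, COC(OC)N(C)C
Why: Condensation at the acetyl methyl group gives enaminone 31; the only free ortho hydroxyl (O6) adds to its β-carbon and dimethylamine is lost. The chromone can therefore only be the 6-linked isomer.

Step 20
Reactants: 13 1,3-bis(methoxymethoxy)benzene
Product: 33 1-bromo-2,4-bis(methoxymethoxy)benzene
Conditions: NBS, MeCN, 0 °C
Reagents that add atoms: N-bromosuccinimide, O=C1CCC(=O)N1Br
Why: Electrophilic bromination para to one acetal oxygen and ortho to the other; the position between the two oxygens is the hindered one.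

Step 21
Reactants: 33 1-bromo-2,4-bis(methoxymethoxy)benzene
Product: 36 [2,4-bis(methoxymethoxy)phenyl]boronic acid, via 2,4-bis(methoxymethoxy)phenyllithium 34 (not isolated), via lithium aryltriisopropoxyborate 35 (not isolated)
Conditions: n-BuLi, THF, −78 °C; B(Oi-Pr)3, −78 °C → rt; H2O
Reagents that add atoms: triisopropyl borate, CC(C)OB(OC(C)C)OC(C)C; water, O
Why: Bromine–lithium exchange, borylation and hydrolysis of the borate.

Step 22
Reactants: 32 chromone; 36 [2,4-bis(methoxymethoxy)phenyl]boronic acid
Product: 37 (2S)-2-ArE-6-[(1R,5S,6R)-5-ArE-6-(ArF-carbonyl)-3-(4-methylpent-3-en-1-yl)cyclohex-2-en-1-yl]-5,7-bis(methoxymethoxy)-2,3-dihydro-4H-chromen-4-one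
Conditions: [Rh(OH)(cod)]2 (3 mol%), (S)-2,2'-bis[bis(3,4,5-trifluorophenyl)phosphino]-6,6'-dimethoxy-1,1'-biphenyl (7 mol%), 36 (3 equiv), toluene/H2O (10:1), 30 °C
Reagents that add atoms: none
Why: Hayashi–Miyaura-type asymmetric 1,4-addition: transmetalation gives an arylrhodium species that inserts the chromone C2=C3 bond, and the chiral bisphosphine selects the face, so C2 is set by the catalyst and not by the distant ring D stereocentres. Water protonates the rhodium enolate; the trisubstituted alkenes and the ring F ketone are inert to arylrhodium.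

Step 23
Reactants: 37 octakis(methoxymethyl) ether
Product: 38 (2S)-2-(2,4-dihydroxyphenyl)-6-[(1R,5S,6R)-6-[2,4-dihydroxy-3-(3-methylbut-2-en-1-yl)benzoyl]-5-(2,4-dihydroxyphenyl)-3-(4-methylpent-3-en-1-yl)cyclohex-2-en-1-yl]-5,7-dihydroxy-2,3-dihydro-4H-chromen-4-one
Conditions: HCl (3 M aq)/MeOH/THF, rt → 40 °C
Reagents that add atoms: none
Why: Acid-catalysed acetal exchange with methanol frees all eight phenols; conditions are kept mild to spare the prenyl group and the C2 configuration.

## Compound list

1 | 2,4-dihydroxybenzaldehyde | O=Cc1ccc(O)cc1O | starting material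
2 | 2,4-bis(methoxymethoxy)benzaldehyde | O=Cc1ccc(OCOC)cc1OCOC | intermediate
3 | 1-ethenyl-2,4-bis(methoxymethoxy)benzene | C=Cc1ccc(OCOC)cc1OCOC | intermediate
4 | trichloroacetyl chloride | O=C(Cl)C(Cl)(Cl)Cl | starting material
5 | dichloroketene (not isolated) | O=C=C(Cl)Cl | intermediate
6 | 3-[2,4-bis(methoxymethoxy)phenyl]-2,2-dichlorocyclobutan-1-one (racemic) | O=C1CC(c2ccc(OCOC)cc2OCOC)C1(Cl)Cl | intermediate
7 | 3-[2,4-bis(methoxymethoxy)phenyl]cyclobutan-1-one | O=C1CC(c2ccc(OCOC)cc2OCOC)C1 | intermediate
8 | 5-bromo-2-methylpent-2-ene | CC(C)=CCCBr | starting material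
9 | lithium acetylide (ethylenediamine complex) | [Li]C#C | starting material
10 | 6-methylhept-5-en-1-yne | C#CCCC=C(C)C | intermediate
11 | (5S)-5-[2,4-bis(methoxymethoxy)phenyl]-3-(4-methylpent-3-en-1-yl)cyclohex-2-en-1-one | CC(C)=CCCC1=CC(=O)C[C@@H](c2ccc(OCOC)cc2OCOC)C1 | intermediate
12 | benzene-1,3-diol (resorcinol) | Oc1cccc(O)c1 | starting material
13 | 1,3-bis(methoxymethoxy)benzene | COCOc1cccc(OCOC)c1 | intermediate
14 | 1-bromo-3-methylbut-2-ene | CC(C)=CCBr | starting material
15 | 2,6-bis(methoxymethoxy)phenyllithium (not isolated) | [Li]c1c(OCOC)cccc1OCOC | intermediate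
16 | 1,3-bis(methoxymethoxy)-2-(3-methylbut-2-en-1-yl)benzene | COCOc1cccc(OCOC)c1CC=C(C)C | intermediate
17 | 2,4-bis(methoxymethoxy)-3-(3-methylbut-2-en-1-yl)phenyllithium (not isolated) | [Li]c1ccc(OCOC)c(CC=C(C)C)c1OCOC | intermediate
18 | lithium (dimethylamino)[2,4-bis(methoxymethoxy)-3-(3-methylbut-2-en-1-yl)phenyl]methanolate (not isolated) | [Li]OC(N(C)C)c1ccc(OCOC)c(CC=C(C)C)c1OCOC | intermediate
19 | 2,4-bis(methoxymethoxy)-3-(3-methylbut-2-en-1-yl)benzaldehyde | O=Cc1ccc(OCOC)c(CC=C(C)C)c1OCOC | intermediate
20 | lithium dienolate of 11 (not isolated) | CC(C)=CCCC1=CC(O[Li])=C[C@@H](c2ccc(OCOC)cc2OCOC)C1 | intermediate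
21 | (5S,6S)-5-ArE-6-[hydroxy(ArF)methyl]-3-(4-methylpent-3-en-1-yl)cyclohex-2-en-1-one (carbinol epimers) | CC(C)=CCCC1=CC(=O)[C@H](C(O)c2ccc(OCOC)c(CC=C(C)C)c2OCOC)[C@@H](c2ccc(OCOC)cc2OCOC)C1 | intermediate
22 | tert-butyldimethylsilyl ether of 21 | CC(C)=CCCC1=CC(=O)[C@H](C(O[Si](C)(C)C(C)(C)C)c2ccc(OCOC)c(CC=C(C)C)c2OCOC)[C@@H](c2ccc(OCOC)cc2OCOC)C1 | intermediate
23 | allylic alcohol from 22 (5,6-trans as in 22; C1 and carbinol epimers) | CC(C)=CCCC1=CC(O)[C@H](C(O[Si](C)(C)C(C)(C)C)c2ccc(OCOC)c(CC=C(C)C)c2OCOC)[C@@H](c2ccc(OCOC)cc2OCOC)C1 | intermediate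
24 | 1-(2,4,6-trihydroxyphenyl)ethan-1-one | CC(=O)c1c(O)cc(O)cc1O | starting material
25 | 1-{3-[(1R,5S,6R)-5-ArE-6-[(tert-butyldimethylsilyloxy)(ArF)methyl]-3-(4-methylpent-3-en-1-yl)cyclohex-2-en-1-yl]-2,4,6-trihydroxyphenyl}ethan-1-one | CC(C)=CCCC1=C[C@@H](c2c(O)cc(O)c(C(C)=O)c2O)[C@H](C(O[Si](C)(C)C(C)(C)C)c2ccc(OCOC)c(CC=C(C)C)c2OCOC)[C@@H](c2ccc(OCOC)cc2OCOC)C1 | intermediate
26 | O4,O6-bis(tert-butyldimethylsilyl) ether of 25 | CC(C)=CCCC1=C[C@@H](c2c(O[Si](C)(C)C(C)(C)C)cc(O[Si](C)(C)C(C)(C)C)c(C(C)=O)c2O)[C@H](C(O[Si](C)(C)C(C)(C)C)c2ccc(OCOC)c(CC=C(C)C)c2OCOC)[C@@H](c2ccc(OCOC)cc2OCOC)C1 | intermediate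
27 | O2-methoxymethyl ether of 26 | CC(C)=CCCC1=C[C@@H](c2c(O[Si](C)(C)C(C)(C)C)cc(O[Si](C)(C)C(C)(C)C)c(C(C)=O)c2OCOC)[C@H](C(O[Si](C)(C)C(C)(C)C)c2ccc(OCOC)c(CC=C(C)C)c2OCOC)[C@@H](c2ccc(OCOC)cc2OCOC)C1 | intermediate
28 | 4,6-dihydroxy-2-(methoxymethoxy)acetophenone with free carbinol (from 27) | CC(C)=CCCC1=C[C@@H](c2c(O)cc(O)c(C(C)=O)c2OCOC)[C@H](C(O)c2ccc(OCOC)c(CC=C(C)C)c2OCOC)[C@@H](c2ccc(OCOC)cc2OCOC)C1 | intermediate
29 | O4-methoxymethyl ether of 28 | CC(C)=CCCC1=C[C@@H](c2c(OCOC)cc(O)c(C(C)=O)c2OCOC)[C@H](C(O)c2ccc(OCOC)c(CC=C(C)C)c2OCOC)[C@@H](c2ccc(OCOC)cc2OCOC)C1 | intermediate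
30 | 1-{3-[(1R,5S,6R)-5-ArE-6-(ArF-carbonyl)-3-(4-methylpent-3-en-1-yl)cyclohex-2-en-1-yl]-6-hydroxy-2,4-bis(methoxymethoxy)phenyl}ethan-1-one | CC(C)=CCCC1=C[C@@H](c2c(OCOC)cc(O)c(C(C)=O)c2OCOC)[C@H](C(=O)c2ccc(OCOC)c(CC=C(C)C)c2OCOC)[C@@H](c2ccc(OCOC)cc2OCOC)C1 | intermediate
31 | (E)-3-(dimethylamino)prop-2-enoyl analogue of 30 (enaminone, not isolated) | CC(C)=CCCC1=C[C@@H](c2c(OCOC)cc(O)c(C(=O)/C=C/N(C)C)c2OCOC)[C@H](C(=O)c2ccc(OCOC)c(CC=C(C)C)c2OCOC)[C@@H](c2ccc(OCOC)cc2OCOC)C1 | intermediate
32 | 6-[(1R,5S,6R)-5-ArE-6-(ArF-carbonyl)-3-(4-methylpent-3-en-1-yl)cyclohex-2-en-1-yl]-5,7-bis(methoxymethoxy)-4H-chromen-4-one | CC(C)=CCCC1=C[C@@H](c2c(OCOC)cc3occc(=O)c3c2OCOC)[C@H](C(=O)c2ccc(OCOC)c(CC=C(C)C)c2OCOC)[C@@H](c2ccc(OCOC)cc2OCOC)C1 | intermediate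
33 | 1-bromo-2,4-bis(methoxymethoxy)benzene | Brc1ccc(OCOC)cc1OCOC | intermediate
34 | 2,4-bis(methoxymethoxy)phenyllithium (not isolated) | [Li]c1ccc(OCOC)cc1OCOC | intermediate
35 | lithium [2,4-bis(methoxymethoxy)phenyl]triisopropoxyborate (not isolated) | [Li+].CC(C)O[B-](OC(C)C)(OC(C)C)c1ccc(OCOC)cc1OCOC | intermediate
36 | [2,4-bis(methoxymethoxy)phenyl]boronic acid | OB(O)c1ccc(OCOC)cc1OCOC | intermediate
37 | (2S)-2-ArE-6-[(1R,5S,6R)-5-ArE-6-(ArF-carbonyl)-3-(4-methylpent-3-en-1-yl)cyclohex-2-en-1-yl]-5,7-bis(methoxymethoxy)-2,3-dihydro-4H-chromen-4-one | CC(C)=CCCC1=C[C@@H](c2c(OCOC)cc3c(c2OCOC)C(=O)C[C@@H](c2ccc(OCOC)cc2OCOC)O3)[C@H](C(=O)c2ccc(OCOC)c(CC=C(C)C)c2OCOC)[C@@H](c2ccc(OCOC)cc2OCOC)C1 | intermediate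
38 | (2S)-2-(2,4-dihydroxyphenyl)-6-[(1R,5S,6R)-6-[2,4-dihydroxy-3-(3-methylbut-2-en-1-yl)benzoyl]-5-(2,4-dihydroxyphenyl)-3-(4-methylpent-3-en-1-yl)cyclohex-2-en-1-yl]-5,7-dihydroxy-2,3-dihydro-4H-chromen-4-one | CC(C)=CCCC1=C[C@@H](c2c(O)cc3c(c2O)C(=O)C[C@@H](c2ccc(O)cc2O)O3)[C@H](C(=O)c2ccc(O)c(CC=C(C)C)c2O)[C@@H](c2ccc(O)cc2O)C1 | target

## Step count and weakest steps

Total step count: 23. Longest linear sequence: 17 steps (steps 1–4, 6, 10–19, 22 and 23, from 1).

Step 6 (key step, the new method). The most likely failures are:
- oligomerisation or cyclotrimerisation of the terminal alkyne on nickel before it meets the ketone;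
- β-hydride elimination from the seven-membered nickelacycle at the aryl-bearing carbon, which would open the ring;
- weak discrimination between the two enantiotopic ring bonds, because the aryl group that makes them different is remote from the metal.

Fallback by known chemistry, setting out from boronic acid 36 and returning at 11:
- Hayashi–Miyaura addition of 36 to cyclohex-2-en-1-one F1 with Rh(acac)(C2H4)2 and (R)-BINAP in dioxane/H2O should give (3R)-3-[2,4-bis(methoxymethoxy)phenyl]cyclohexan-1-one F2.
- Kinetic enolisation away from the aryl-bearing carbon (LiN(i-Pr)2, Me3SiCl) gives the trimethylsilyl enol ether F3, and Saegusa–Ito oxidation with Pd(OAc)2 gives (5R)-5-[2,4-bis(methoxymethoxy)phenyl]cyclohex-2-en-1-one F4.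
- 1,2-Addition of (4-methylpent-3-en-1-yl)magnesium bromide F5 (from 8 and Mg) in the presence of CeCl3 gives the tertiary allylic alcohol F6.
- Babler–Dauben oxidative transposition with pyridinium chlorochromate (C5H5NH[CrO3Cl]) gives 11. The descriptor at the aryl-bearing carbon changes from R to S only because the ranking of its two methylene neighbours changes.

Step 13. The acid may also ionise the electron-rich benzylic silyl ether, followed by capture of that cation by a neighbouring ring A hydroxyl or by 24. Methoxymethyl groups may be lost or transferred, the allyl cation may lose a proton to a diene, and a ring A hydroxyl may add to the C1=C2 alkene on prolonged exposure.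

Fallback, from 23 back to 25: the alcohol is converted with methyl chloroformate and pyridine into the allylic methyl carbonate F7. F7 is coupled with 24 under neutral Tsuji–Trost conditions (Pd(PPh3)4, THF, 50 °C). Ionisation by zerovalent palladium and attack of the soft carbon nucleophile at the less hindered allyl terminus C3, opposite the metal, give 25 without any Brønsted acid. The outcome is stereospecific, so it depends on the carbonate epimer used.

Step 22. Insertion into the hindered, electron-rich chromone may be slow, so that protodeboronation of the ortho-alkoxy boronic acid and hydroxide-induced opening of the chromone compete. Facial selectivity may also erode with an ortho-substituted aryl group.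

Fallback, from 30 and 2 back to 37: Claisen–Schmidt condensation (KOH, EtOH) gives the 2'-hydroxychalcone F8. Oxa-Michael closure through the only free ortho hydroxyl (NaOAc, EtOH, reflux) gives 37 together with its C2 epimer, the (2R)-flavanone F9. The two are diastereomers and are separated by chromatography, and F9 is returned to F8 with base and cyclised again.

Step 23. Under protic acid the freed ring F phenols may add to the prenyl alkene (chroman formation). The benzylic C2–O bond next to the electron-rich ring B may heterolyse, with loss of the C2 configuration. Cleavage of eight acetals may stall before completion.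

Fallback, from 37 to 38: the acetals are exchanged under aprotic, base-buffered conditions (Me3SiOTf, 2,2'-bipyridyl, CH2Cl2, 0 °C). This transfers each methoxymethyl group to the bipyridyl and leaves the octakis(trimethylsilyl) ether F10. Neutral hydrolysis of F10 with water then gives 38 without any strong Brønsted acid.

## Further compounds

F1 | step 6 | cyclohex-2-en-1-one | O=C1C=CCCC1
F2 | step 6 | (3R)-3-[2,4-bis(methoxymethoxy)phenyl]cyclohexan-1-one | O=C1C[C@H](c2ccc(OCOC)cc2OCOC)CCC1
F3 | step 6 | trimethylsilyl enol ether of F2 (C1=C6 isomer) | C[Si](C)(C)OC1=CCC[C@@H](c2ccc(OCOC)cc2OCOC)C1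
F4 | step 6 | (5R)-5-[2,4-bis(methoxymethoxy)phenyl]cyclohex-2-en-1-one | O=C1C[C@H](c2ccc(OCOC)cc2OCOC)CC=C1
F5 | step 6 | (4-methylpent-3-en-1-yl)magnesium bromide | CC(C)=CCC[Mg]Br
F6 | step 6 | 5-[2,4-bis(methoxymethoxy)phenyl]-1-(4-methylpent-3-en-1-yl)cyclohex-2-en-1-ol (C5 as in F4; C1 epimers) | CC(C)=CCCC1(O)C=CC[C@@H](c2ccc(OCOC)cc2OCOC)C1
F7 | step 13 | methyl carbonate of allylic alcohol 23 | CC(C)=CCCC1=CC(OC(=O)OC)[C@H](C(O[Si](C)(C)C(C)(C)C)c2ccc(OCOC)c(CC=C(C)C)c2OCOC)[C@@H](c2ccc(OCOC)cc2OCOC)C1
F8 | step 22 | 2'-hydroxychalcone from 30 and 2 | CC(C)=CCCC1=C[C@@H](c2c(OCOC)cc(O)c(C(=O)/C=C/c3ccc(OCOC)cc3OCOC)c2OCOC)[C@H](C(=O)c2ccc(OCOC)c(CC=C(C)C)c2OCOC)[C@@H](c2ccc(OCOC)cc2OCOC)C1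
F9 | step 22 | (2R)-epimer of 37 | CC(C)=CCCC1=C[C@@H](c2c(OCOC)cc3c(c2OCOC)C(=O)C[C@H](c2ccc(OCOC)cc2OCOC)O3)[C@H](C(=O)c2ccc(OCOC)c(CC=C(C)C)c2OCOC)[C@@H](c2ccc(OCOC)cc2OCOC)C1
F10 | step 23 | octakis(trimethylsilyl) ether of 38 | CC(C)=CCCC1=C[C@@H](c2c(O[Si](C)(C)C)cc3c(c2O[Si](C)(C)C)C(=O)C[C@@H](c2ccc(O[Si](C)(C)C)cc2O[Si](C)(C)C)O3)[C@H](C(=O)c2ccc(O[Si](C)(C)C)c(CC=C(C)C)c2O[Si](C)(C)C)[C@@H](c2ccc(O[Si](C)(C)C)cc2O[Si](C)(C)C)C1
A1 | alternative 1 | 4-[2,4-bis(methoxymethoxy)phenyl]-6-{(E)-2-[2,6-bis(methoxymethoxy)-4-(tert-butyldimethylsilyloxy)phenyl]ethenyl}-6-(4-methylpent-3-en-1-yl)oxan-2-one (styryl group trans to the 4-aryl group) | O=C1C[C@@H](c2ccc(OCOC)cc2OCOC)C[C@](CCC=C(C)C)(/C=C/c2c(OCOC)cc(O[Si](C)(C)C(C)(C)C)cc2OCOC)O1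
A2 | alternative 1 | all-cis 2,6-diaryl-4-(4-methylpent-3-enyl)cyclohex-3-ene-1-carboxylic acid | CC(C)=CCCC1=C[C@@H](c2c(OCOC)cc(O[Si](C)(C)C(C)(C)C)cc2OCOC)[C@@H](C(=O)O)[C@@H](c2ccc(OCOC)cc2OCOC)C1
A3 | alternative 2 | ring D siloxyalkyne (triisopropylsilyloxyethynyl group on C3, tert-butyldimethylsilyloxymethyl group on C4) | CC(C)=CCCC1=C[C@@H](C#CO[Si](C(C)C)(C(C)C)C(C)C)[C@H](CO[Si](C)(C)C(C)(C)C)[C@@H](c2ccc(OCOC)cc2OCOC)C1
A4 | alternative 2 | 3-(allyloxy)cyclobut-2-en-1-one | O=C1C=C(OCC=C)C1
A5 | alternative 2 | cyclohexene with a 2-hydroxy-4-allyloxy-6-(triisopropylsilyloxy)phenyl ring A on C3 | CC(C)=CCCC1=C[C@@H](c2c(O)cc(OCC=C)cc2O[Si](C(C)C)(C(C)C)C(C)C)[C@H](CO[Si](C)(C)C(C)(C)C)[C@@H](c2ccc(OCOC)cc2OCOC)C1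
A6 | alternative 3 | terminal ynone on C4 of the hexakis(methoxymethyl) flavanone–cyclohexene | CC(C)=CCCC1=C[C@@H](c2c(OCOC)cc3c(c2OCOC)C(=O)C[C@@H](c2ccc(OCOC)cc2OCOC)O3)[C@H](C(=O)C#C)[C@@H](c2ccc(OCOC)cc2OCOC)C1
A7 | alternative 3 | 1-methoxy-2-(3-methylbut-2-en-1-yl)-1,3-bis(trimethylsilyloxy)buta-1,3-diene (drawn as one ketene-acetal isomer) | CO/C(O[Si](C)(C)C)=C(/CC=C(C)C)C(=C)O[Si](C)(C)C
A8 | alternative 3 | hexakis(methoxymethyl) ether of the target with free hydroxyls on the aroyl ring | CC(C)=CCCC1=C[C@@H](c2c(OCOC)cc3c(c2OCOC)C(=O)C[C@@H](c2ccc(OCOC)cc2OCOC)O3)[C@H](C(=O)c2ccc(O)c(CC=C(C)C)c2O)[C@@H](c2ccc(OCOC)cc2OCOC)C1
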